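**Retrosynthetic overview**

1. Last disconnection: the C3–O ester bond, giving the 2,3-trans alcohol and (Z)-2-(acetoxymethyl)but-2-enoic acid; the Z geometry is fixed early as a (Z)-2-iodoalkene from crotonaldehyde and carried through carboxylation with retention.
2. Key disconnection (benzofuran numbering): the C3a–C3 bond of the dihydrofuran ring (ring B; the benzene ring is ring A). A C3a aryl–chromium, made from an aryl iodide with NiCl2/CrCl2, adds to a C3 aldehyde (5-exo-trig). One operation closes ring B, creates the benzylic carbinol, sets C3 trans to C2 and removes the iodine, with the C5 acetyl and the isopropenyl group unprotected.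
3. Enabling feature: C3 is a carbinol carbon bonded directly to C3a. C3a lies ortho to O1 and para to the C6 methoxy group, the site that iodination selects. C7a lies para to the C5 acetyl group, so the O1–C7a bond comes from SNAr of fluoride by a secondary alkoxide.
4. The C2 stereocentre and its isopropenyl group come from prenol: Sharpless epoxidation, then aluminium amide isomerisation of the epoxide to the allylic alcohol.
5. Ring order: ring A is bought as an acetophenone; ring B is the only ring formed, in the key step.

Key step: step 8

Remark: prenol, 1-(4-fluoro-2-methoxyphenyl)ethan-1-one and (E)-crotonaldehyde are taken as commercial; the enantiomeric purity delivered by step 1 can be raised, if needed, by recrystallising a crystalline intermediate.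

**Route**

Step 1
Reactants: 1 3-methylbut-2-en-1-ol (prenol)
Product: 2 [(2S)-3,3-dimethyloxiran-2-yl]methanol
Conditions: Ti(OiPr)4 (cat.), L-(+)-diethyl tartrate (cat.), t-BuOOH, 4 Å molecular sieves, CH2Cl2, −20 °C
Reagents that add atoms: tert-butyl hydroperoxide CC(C)(C)OO
Why: Sharpless asymmetric epoxidation of a primary allylic alcohol; with L-(+)-diethyl tartrate the titanium tartrate peroxide complex should deliver oxygen to the alkene face that makes the CH2OH-bearing epoxide carbon S (the established tartrate face rule), and this carbon becomes C2 of the target.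

Step 2
Reactants: 2 [(2S)-3,3-dimethyloxiran-2-yl]methanol
Product: 3 (3S)-3-{[(4-methoxyphenyl)methoxy]methyl}-2,2-dimethyloxirane
Conditions: NaH, 4-methoxybenzyl chloride, Bu4NI (cat.), THF, 0 → 25 °C
Reagents that add atoms: 4-methoxybenzyl chloride COc1ccc(CCl)cc1
Why: Williamson ether synthesis on the primary alkoxide (iodide catalysis), run cold and briefly so that Payne rearrangement of the epoxy alkoxide stays minor; the stereocentre is not touched.

Step 3
Reactants: 3 (3S)-3-{[(4-methoxyphenyl)methoxy]methyl}-2,2-dimethyloxirane
Product: 4 (2R)-1-[(4-methoxyphenyl)methoxy]-3-methylbut-3-en-2-ol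
Conditions: Et2AlCl, lithium 2,2,6,6-tetramethylpiperidide, toluene, 0 °C
Reagents that add atoms: none
Why: Aluminium amide mediated isomerisation of an epoxide to an allylic alcohol: aluminium binds the epoxide oxygen and the hindered amide removes a methyl proton in a syn elimination that breaks the tertiary C–O bond, so the isopropenyl group appears while the carbinol carbon keeps its geometry (the descriptor changes from S to R only because the CIP priorities change).

Step 4
Reactants: 5 1-(4-fluoro-2-methoxyphenyl)ethan-1-one
Product: 6 1-(4-fluoro-5-iodo-2-methoxyphenyl)ethan-1-one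
Conditions: N-iodosuccinimide, CF3CO2H, MeCN, 25 → 60 °C
Reagents that add atoms: N-iodosuccinimide O=C1CCC(=O)N1I
Why: Electrophilic aromatic iodination; the position para to the methoxy group, ortho to fluorine and meta to the acetyl group is the most activated and least hindered one, so iodine should enter at C5 of the acetophenone (the later C3a).

Step 5
Reactants: 4 (2R)-1-[(4-methoxyphenyl)methoxy]-3-methylbut-3-en-2-ol, 6 1-(4-fluoro-5-iodo-2-methoxyphenyl)ethan-1-one
Product: 8 1-[5-iodo-2-methoxy-4-({(2R)-1-[(4-methoxyphenyl)methoxy]-3-methylbut-3-en-2-yl}oxy)phenyl]ethan-1-one, via sodium alkoxide 7 (not isolated)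
Conditions: NaH, DMF, 0 °C; then 6, 0 → 25 °C
Reagents that add atoms: none
Why: Nucleophilic aromatic substitution (addition–elimination through a Meisenheimer complex stabilised by the para acetyl group) of fluoride by the secondary alkoxide; no bond at the stereocentre is broken, so its configuration is retained (R).

Step 6
Reactants: 8 1-[5-iodo-2-methoxy-4-({(2R)-1-[(4-methoxyphenyl)methoxy]-3-methylbut-3-en-2-yl}oxy)phenyl]ethan-1-one
Product: 9 1-(4-{[(2R)-1-hydroxy-3-methylbut-3-en-2-yl]oxy}-5-iodo-2-methoxyphenyl)ethan-1-one
Conditions: DDQ, CH2Cl2/pH 7 buffer, 0 → 25 °C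
Reagents that add atoms: none
Why: Oxidative cleavage of the p-methoxybenzyl ether by DDQ (hydride abstraction at the electron-rich benzylic position, then hydrolysis of the oxocarbenium ion) should free the primary alcohol without touching the aryl iodide, the ketone or the 1,1-disubstituted alkene.

Step 7
Reactants: 9 1-(4-{[(2R)-1-hydroxy-3-methylbut-3-en-2-yl]oxy}-5-iodo-2-methoxyphenyl)ethan-1-one
Product: 10 (2R)-2-(4-acetyl-2-iodo-5-methoxyphenoxy)-3-methylbut-3-enal
Conditions: Dess–Martin periodinane, pyridine, CH2Cl2, 0 °C
Reagents that add atoms: none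
Why: Dess–Martin oxidation under mild, buffered conditions should give the α-aryloxy β,γ-unsaturated aldehyde without enolisation; because this aldehyde can epimerise or move its double bond into conjugation, it is not purified but used at once in step 8.

Step 8
Reactants: 10 (2R)-2-(4-acetyl-2-iodo-5-methoxyphenoxy)-3-methylbut-3-enal
Product: 12 1-[(2R,3S)-3-hydroxy-6-methoxy-2-(prop-1-en-2-yl)-2,3-dihydro-1-benzofuran-5-yl]ethan-1-one, via arylchromium dichloride 11 (not isolated)
Conditions: CrCl2 (5 equiv), NiCl2 (2 mol %), DMF, 25 °C; aqueous work-up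
Reagents that add atoms: none
Why: CrCl2 reduces NiCl2 to zerovalent nickel, which inserts into the C3a–I bond; transmetalation to trivalent chromium gives arylchromium 11, which adds to the C3 aldehyde to give a chromium alkoxide that is hydrolysed to 12 on work-up. The closest known reaction type is the intramolecular Nozaki–Hiyama–Kishi arylation of an aldehyde. Ring B (O1–C2–C3–C3a–C7a) is closed in the 5-exo-trig mode, the carbonyl oxygen ending outside the ring. The new stereocentre C3 is controlled by C2: in the compact transition state the chromium-bound carbonyl oxygen with its ligand sphere should turn to the ring face opposite to the isopropenyl group, which gives the 2,3-trans (2R,3S) alcohol. The step needs chemoselectivity for the aldehyde over the C5 acetyl group and the isopropenyl double bond (organochromium reagents add to aldehydes far faster than to ketones and do not carbometalate unactivated alkenes), regioselectivity (fixed by the iodine at C3a) and preservation of C2 (neutral, non-basic medium and fast intramolecular capture).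

Step 9
Reactants: 13 (2E)-but-2-enal (crotonaldehyde)
Product: 14 (2Z)-2-iodobut-2-enal
Conditions: I2, K2CO3, DMAP (cat.), THF/H2O, 25 °C
Reagents that add atoms: iodine II
Why: α-Iodination of an enal by a Baylis–Hillman-type addition–elimination sequence (conjugate addition of DMAP, iodination of the enolate, loss of DMAP), which should give the Z iodo enal with methyl and iodine cis.

Step 10
Reactants: 14 (2Z)-2-iodobut-2-enal
Product: 15 (2Z)-2-iodobut-2-en-1-ol
Conditions: NaBH4, CeCl3·7H2O, MeOH, 0 °C
Reagents that add atoms: none
Why: Luche 1,2-reduction of the enal, which should leave the vinyl iodide and its geometry intact.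

Step 11
Reactants: 15 (2Z)-2-iodobut-2-en-1-ol
Product: 17 (2Z)-2-(hydroxymethyl)but-2-enoic acid, via dilithio alkenyl alkoxide 16 (not isolated)
Conditions: n-BuLi (1 equiv), Et2O, −78 °C; t-BuLi (2 equiv), −78 °C; CO2, −78 → 0 °C; aq. HCl
Reagents that add atoms: carbon dioxide O=C=O
Why: Deprotonation of the hydroxyl group and iodine–lithium exchange give a configurationally stable alkenyllithium that is carboxylated with retention, so the carboxyl group should end up cis to the methyl group (Z acid).

Step 12
Reactants: 17 (2Z)-2-(hydroxymethyl)but-2-enoic acid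
Product: 18 (2Z)-2-[(acetyloxy)methyl]but-2-enoic acid
Conditions: Ac2O, pyridine, CH2Cl2, 0 → 25 °C; then H2O
Reagents that add atoms: acetic anhydride CC(=O)OC(C)=O
Why: O-Acetylation of the primary allylic alcohol without a nucleophilic amine catalyst (the mixed anhydride formed at the carboxyl group is hydrolysed in the aqueous work-up), so no addition–elimination path that could scramble the double bond geometry is opened.

Step 13
Reactants: 18 (2Z)-2-[(acetyloxy)methyl]but-2-enoic acid, 12 1-[(2R,3S)-3-hydroxy-6-methoxy-2-(prop-1-en-2-yl)-2,3-dihydro-1-benzofuran-5-yl]ethan-1-one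
Product: 20 (2R,3S)-5-acetyl-6-methoxy-2-(prop-1-en-2-yl)-2,3-dihydro-1-benzofuran-3-yl (2Z)-2-[(acetyloxy)methyl]but-2-enoate, via mixed anhydride 19 (not isolated)
Conditions: 2,4,6-trichlorobenzoyl chloride, Et3N, toluene, 25 °C; then 12, toluene, 75 °C
Reagents that add atoms: none
Why: Yamaguchi-type esterification through the 2,4,6-trichlorobenzoyl mixed anhydride without DMAP, the protocol suited to angelic acid type (Z)-2-alkenoic acids, should acylate the secondary benzylic alcohol with retention at C3 and without Z to E isomerisation.

**Compound list**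

1 | 3-methylbut-2-en-1-ol (prenol) | CC(C)=CCO | starting material
2 | [(2S)-3,3-dimethyloxiran-2-yl]methanol | CC1(C)O[C@H]1CO | intermediate
3 | (3S)-3-{[(4-methoxyphenyl)methoxy]methyl}-2,2-dimethyloxirane | CC1(C)O[C@H]1COCc1ccc(OC)cc1 | intermediate
4 | (2R)-1-[(4-methoxyphenyl)methoxy]-3-methylbut-3-en-2-ol | C=C(C)[C@@H](O)COCc1ccc(OC)cc1 | intermediate
5 | 1-(4-fluoro-2-methoxyphenyl)ethan-1-one | CC(=O)c1ccc(F)cc1OC | starting material
6 | 1-(4-fluoro-5-iodo-2-methoxyphenyl)ethan-1-one | CC(=O)c1cc(I)c(F)cc1OC | intermediate
7 | sodium (2R)-1-[(4-methoxyphenyl)methoxy]-3-methylbut-3-en-2-olate (formed in the flask) | C=C(C)[C@@H]([O-])COCc1ccc(OC)cc1.[Na+] | intermediate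
8 | 1-[5-iodo-2-methoxy-4-({(2R)-1-[(4-methoxyphenyl)methoxy]-3-methylbut-3-en-2-yl}oxy)phenyl]ethan-1-one | C=C(C)[C@@H](Oc1cc(OC)c(C(C)=O)cc1I)COCc1ccc(OC)cc1 | intermediate
9 | 1-(4-{[(2R)-1-hydroxy-3-methylbut-3-en-2-yl]oxy}-5-iodo-2-methoxyphenyl)ethan-1-one | C=C(C)[C@@H](Oc1cc(OC)c(C(C)=O)cc1I)CO | intermediate
10 | (2R)-2-(4-acetyl-2-iodo-5-methoxyphenoxy)-3-methylbut-3-enal | C=C(C)[C@@H](Oc1cc(OC)c(C(C)=O)cc1I)C=O | intermediate
11 | {5-acetyl-4-methoxy-2-[((2R)-3-methyl-1-oxobut-3-en-2-yl)oxy]phenyl}chromium dichloride (trivalent chromium, formed in the flask) | C=C(C)[C@@H](Oc1cc(OC)c(C(C)=O)cc1[Cr](Cl)Cl)C=O | intermediate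
12 | 1-[(2R,3S)-3-hydroxy-6-methoxy-2-(prop-1-en-2-yl)-2,3-dihydro-1-benzofuran-5-yl]ethan-1-one (2,3-trans alcohol) | C=C(C)[C@H]1Oc2cc(OC)c(C(C)=O)cc2[C@@H]1O | intermediate
13 | (2E)-but-2-enal (crotonaldehyde) | C/C=C/C=O | starting material
14 | (2Z)-2-iodobut-2-enal | C/C=C(\I)C=O | intermediate
15 | (2Z)-2-iodobut-2-en-1-ol | C/C=C(\I)CO | intermediate
16 | lithium (2E)-2-lithiobut-2-en-1-olate (formed in the flask) | C/C=C(\[Li])CO[Li] | intermediate
17 | (2Z)-2-(hydroxymethyl)but-2-enoic acid | C/C=C(\C(=O)O)CO | intermediate
18 | (2Z)-2-[(acetyloxy)methyl]but-2-enoic acid | C/C=C(\C(=O)O)COC(C)=O | intermediate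
19 | (2Z)-2-[(acetyloxy)methyl]but-2-enoic 2,4,6-trichlorobenzoic anhydride (formed in the flask) | C/C=C(\C(=O)OC(=O)c1c(Cl)cc(Cl)cc1Cl)COC(C)=O | intermediate
20 | (2R,3S)-5-acetyl-6-methoxy-2-(prop-1-en-2-yl)-2,3-dihydro-1-benzofuran-3-yl (2Z)-2-[(acetyloxy)methyl]but-2-enoate (CNP0221694.1) | C=C(C)[C@H]1Oc2cc(OC)c(C(C)=O)cc2[C@@H]1OC(=O)/C(=C\C)COC(C)=O | target

**Step count and risks**

Total step count: 13.
Longest linear sequence: 8 steps (steps 1, 2, 3, 5, 6, 7, 8, 13).

Three steps most likely to fail:

1. Step 8 (key step). Process: attack of the aryl–chromium on the wrong face of the aldehyde, that is, insufficient 2,3-trans selectivity in the ring closure. The fallback sets out from aldehyde 10 and comes back to the route at target 20. The cis alcohol that the cyclisation of 10 would then deliver, 1-[(2R,3R)-3-hydroxy-6-methoxy-2-(prop-1-en-2-yl)-2,3-dihydro-1-benzofuran-5-yl]ethan-1-one F1, is separated from 12 and esterified with acid 18 under Mitsunobu conditions (PPh3, DIAD, THF, 0 °C). The carboxylate displaces the activated C3 oxygen with inversion and should give 20 directly. C3 is then set in the C–O bond formation instead of in the C–C bond formation, and step 13 is not needed for this material.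

2. Step 13. Process: Z to E isomerisation of the enoate and loss of its allylic acetate through reversible conjugate addition to the activated acyl donor, together with elimination of the benzylic C3 oxygen on heating. The fallback sets out from alcohol 12 and comes back at target 20. Alcohol 12 is converted with Cl3CCN and catalytic DBU (CH2Cl2, 0 °C) into (2R,3S)-5-acetyl-6-methoxy-2-(prop-1-en-2-yl)-2,3-dihydro-1-benzofuran-3-yl 2,2,2-trichloroethanimidate F2, which is warmed with acid 18 in toluene without a promoter. The acid protonates the imidate, and the carboxylate should capture the benzylic C3 position (stabilised by O1 and the para methoxy group) on the face opposite to the isopropenyl group. The acid reacts as an oxygen nucleophile and is never activated at its carbonyl group.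

3. Step 5. Process: deprotonation of the acetyl group by the alkoxide (enolate formation and aldol condensation) in competition with fluoride displacement. The fallback is a base-free Mitsunobu etherification, which inverts the carbinol carbon and therefore needs the enantiomeric alcohol; it sets out from 1 and 6 and comes back at aryl ether 8. Steps 1 to 3 are run with D-(−)-diethyl tartrate to give in turn [(2R)-3,3-dimethyloxiran-2-yl]methanol F3, (3R)-3-{[(4-methoxyphenyl)methoxy]methyl}-2,2-dimethyloxirane F4 and (2S)-1-[(4-methoxyphenyl)methoxy]-3-methylbut-3-en-2-ol F5. Fluoride 6 is converted into 1-(4-hydroxy-5-iodo-2-methoxyphenyl)ethan-1-one F6 with acetohydroxamic acid and K2CO3 in DMSO at 80 °C (a hydroxide surrogate for activated aryl fluorides). PPh3 and DIAD in toluene at 0 °C then join F5 and F6 with inversion to give 8.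

**Further compounds**

F1 | step 8 | 1-[(2R,3R)-3-hydroxy-6-methoxy-2-(prop-1-en-2-yl)-2,3-dihydro-1-benzofuran-5-yl]ethan-1-one | C=C(C)[C@H]1Oc2cc(OC)c(C(C)=O)cc2[C@H]1O
F2 | step 13 | (2R,3S)-5-acetyl-6-methoxy-2-(prop-1-en-2-yl)-2,3-dihydro-1-benzofuran-3-yl 2,2,2-trichloroethanimidate | C=C(C)[C@H]1Oc2cc(OC)c(C(C)=O)cc2[C@@H]1OC(=N)C(Cl)(Cl)Cl
F3 | step 5 | [(2R)-3,3-dimethyloxiran-2-yl]methanol | CC1(C)O[C@@H]1CO
F4 | step 5 | (3R)-3-{[(4-methoxyphenyl)methoxy]methyl}-2,2-dimethyloxirane | CC1(C)O[C@@H]1COCc1ccc(OC)cc1
F5 | step 5 | (2S)-1-[(4-methoxyphenyl)methoxy]-3-methylbut-3-en-2-ol | C=C(C)[C@H](O)COCc1ccc(OC)cc1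
F6 | step 5 | 1-(4-hydroxy-5-iodo-2-methoxyphenyl)ethan-1-one | CC(=O)c1cc(I)c(O)cc1OC
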